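**Retrosynthetic overview**
The strategy rests on the unbranched, fully saturated C25 acyl chain (C1 carbonyl to C25 methyl), which carries no stereocentre. Its C10–C11 single bond is treated as a hydrogenated C10=C11 alkene.
Retro-cross-metathesis of that alkene gives a C1–C10 piece capped by =CH2 (2-phenylethyl undec-10-enoate) and a C11–C25 piece capped by =CH2 (1-hexadecene). The two caps leave as ethylene, and 10 + 15 = 25 chain carbons.
The ester C(=O)–O bond is then disconnected to undec-10-enoic acid and 2-phenylethanol. In the forward direction the ester is made first and no protecting group is needed.
No ring is formed. The only ring, the phenyl ring, is bought with the alcohol, and its O–CH2–CH2–Ph link is homobenzylic and should survive the final hydrogenation.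

Key step: step 2

Assumption: the cross-metathesis product is expected as an E/Z mixture in which E should predominate. It is named and drawn as the E isomer, and both isomers lead to the same saturated chain.

Step 1
Reactants: 1 undec-10-enoic acid; 2 2-phenylethanol
Product: 3 2-phenylethyl undec-10-enoate
Conditions: p-TsOH·H2O (5 mol%), toluene, reflux, Dean–Stark trap
Reagents that add atoms: none
Why: Fischer esterification of an unhindered primary alcohol with an unbranched acid is driven to completion by azeotropic removal of water, and the isolated terminal alkene, the phenyl ring and the new ester are inert to a catalytic sulfonic acid in toluene.

Step 2
Reactants: 3 2-phenylethyl undec-10-enoate; 4 1-hexadecene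
Product: 5 2-phenylethyl (E)-pentacos-10-enoate
Conditions: 4 (4 equiv), second-generation Grubbs catalyst (H2IMes)(PCy3)Cl2Ru=CHPh (2 mol%), 1,4-benzoquinone (10 mol%), CH2Cl2, 40 °C, Ar sparge
Reagents that add atoms: none
Why: Olefin cross-metathesis by the Chauvin mechanism: after loss of PCy3 the ruthenium benzylidene adds across the terminal C=C of 3 or 4 in a [2+2] sense, the ruthenacyclobutane cleaves to a new alkylidene, and this engages the other partner in the same way, so that C10 of 3 and C2 of 4 become the C10=C11 double bond of 5 while the two =CH2 termini leave together as ethylene, whose removal in the argon stream pulls the equilibrium forward. The closest known reaction type is the ruthenium-carbene cross-metathesis of ω-unsaturated fatty esters with linear α-olefins, so the step applies established chemistry to a new pair of partners. No ring is closed and no stereocentre is created, the phenyl ring is a spectator, and the E geometry expected under thermodynamic control is of no account because step 3 removes the double bond. The selectivity needed is cross- over self-metathesis, and the substrates cannot supply it, since both are unhindered, electronically neutral monosubstituted alkenes of equal reactivity; it is imposed by stoichiometry instead, an excess of the inexpensive 4 steering 3 toward 5, and self-metathesis of 3 stays reversible under the conditions. What the substrate does secure is compatibility and separability: the ester lies eight methylene groups away from the alkene and cannot chelate the carbene, and its single polar group places 5 between the ester-free hydrocarbons and any diester on silica gel. Positional fidelity of the double bond, on which the exact C25 length depends, is guarded by 1,4-benzoquinone, which intercepts the ruthenium hydrides that cause alkene migration, and by the mild temperature.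

Step 3
Reactants: 5 2-phenylethyl (E)-pentacos-10-enoate
Product: 6 2-phenylethyl pentacosanoate
Conditions: H2 (1 atm), 10% Pd/C, EtOAc, 35 °C
Reagents that add atoms: none
Why: Heterogeneous catalytic hydrogenation adds H2 to the unhindered 1,2-disubstituted alkene on the palladium surface at atmospheric pressure, conditions under which the phenyl ring is not reduced and the ester is not cleaved because its O–CH2 carbon is homobenzylic (O–CH2–CH2–Ph) and not benzylic, and both alkene isomers converge on the achiral saturated chain of 6.

**Compound list**
1 | undec-10-enoic acid | C=CCCCCCCCCC(=O)O | starting material
2 | 2-phenylethanol | OCCc1ccccc1 | starting material
3 | 2-phenylethyl undec-10-enoate | C=CCCCCCCCCC(=O)OCCc1ccccc1 | intermediate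
4 | 1-hexadecene | C=CCCCCCCCCCCCCCC | starting material
5 | 2-phenylethyl (E)-pentacos-10-enoate | CCCCCCCCCCCCCC/C=C/CCCCCCCCC(=O)OCCc1ccccc1 | intermediate
6 | 2-phenylethyl pentacosanoate | CCCCCCCCCCCCCCCCCCCCCCCCC(=O)OCCc1ccccc1 | target

Total step count: 3
Longest linear sequence: 3 steps (1 → 3 → 5 → 6)

**Steps most likely to fail**

1. Step 2.
   - Risk: self-metathesis competes statistically with the cross reaction, and the catalyst may decay before 3 is consumed. Hydride-mediated migration of the double bond before coupling would shift the chain length by single carbons and give homologues that cannot be separated. For the same reason a high-purity grade of 4, filtered through neutral alumina, should be used.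
   - Fallback: an alkene-free sp3–sp3 coupling that sets out from 2 and comes back at 6. Compound 2 is esterified with commercial 11-bromoundecanoic acid under the conditions of step 1 to give 2-phenylethyl 11-bromoundecanoate F1. Commercial tetradecylmagnesium chloride is then added slowly to F1 in THF/NMP with catalytic Li2CuCl4 at 0–20 °C. This copper-catalysed Kochi-type alkyl–alkyl coupling should outpace addition to the ester. It should form the C11–C12 bond and deliver 6 directly (11 + 14 = 25 chain carbons). No double bond is ever present, so chain-length scrambling by migration is excluded.

2. Step 3.
   - Risk: traces of ruthenium, phosphine or quinone carried over from step 2 may poison the palladium surface, and the waxy product may crystallise onto the catalyst. Either would stop the saturation short of completion.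
   - Fallback: a metal-free reduction that sets out from 5 and comes back at 6. Excess p-toluenesulfonyl hydrazide and NaOAc in refluxing DME/water generate diimide F2. This should transfer two hydrogen atoms to the C10=C11 bond through a concerted cyclic transition state. It should leave the phenyl ring and the ester untouched and is indifferent to catalyst poisons.

3. Step 1.
   - Risk: the reaction may stall at equilibrium if water removal is inefficient. Acid-promoted side reactions at reflux are also possible, such as migration of the terminal double bond or self-condensation of the alcohol.
   - Fallback: a Steglich esterification at room temperature that sets out from 1 (with 2) and comes back at 3. N,N'-Dicyclohexylcarbodiimide in CH2Cl2 activates 1 as O-(undec-10-enoyl)-N,N'-dicyclohexylisourea F3. Catalytic DMAP then relays the acyl group to 2. The coupling is irreversible and essentially neutral, so neither an equilibrium nor a strong acid is involved. The urea by-product is removed by filtration and trituration with hexane.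

**Further compounds**
F1 | step 2 | 2-phenylethyl 11-bromoundecanoate | BrCCCCCCCCCCC(=O)OCCc1ccccc1
F2 | step 3 | diimide | N=N
F3 | step 1 | O-(undec-10-enoyl)-N,N'-dicyclohexylisourea | C=CCCCCCCCCC(=O)OC(=NC1CCCCC1)NC1CCCCC1
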